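(The earlier runs and the new flask are calculated for substances that don't exist, and the scatter is random.)

Molar is the unit to think in here: I carry one concentration, em, the [D] at which closure to G and bimolecular loss of D go equally fast (the field's effective molarity).

| flask | D | temperature | remark | time |
|---|---|---|---|---|
| eta | 0.013 M | 45 °C | run made earlier |  |
| alpha | 0.030 M | 80 °C | run made earlier |  |
| dusk | 0.020 M | 90 °C |  | 10 d |
| summer | 0.020 M | 50 °C |  | 10 d |
| midnight | 0.020 M | 70 °C |  | 10 d |
| dawn | 0.020 M | 110 °C |  | 10 d |

- eta (time / d: G / %, D / %): 4.00: 2.8, 42.1; 12.0: 5.9, 15.8; 25.0: 7.8, 5.8; 30.0: 7.7, 3.9; 50.0: 8.7, 1.9; 60.0: 8.8, 0.3; 80.0: 10.6, 0.5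
- alpha (time / d: G / %, D / %): 1.04: 19.2, 0.4; 1.67: 19.2, 1.2; 2.50: 19.1, 0.6; 4.00: 19.6, 0; 5.00: 18.7, 0; 8.00: 19.7, 0; 12.0: 19.8, 0

(standard deviation of a reading: 0.5 percentage points)

- percentages count the D that a species holds: one Z or E counts as two
- percentages count the D that a species holds: one Q counts as three
- reactions considered so far: D + Z -> Q; 2 D -> Z; D -> G; D + G -> E

1. the flask that comes out highest in amount of G, in percent of the D charged, or "all alike" when all lie within 1.5 percentage points (dusk / summer / midnight / dawn / all alike)
2. G at the end, in percent of the D charged, dusk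
3. G at the end, in percent of the D charged, summer
4. G at the end, in percent of the D charged, midnight
5. G at the end, in percent of the D charged, dawn

I build dawn up step by step. Take D → G by itself: G ends at 100 percent of the charge. Now add dimerisation of D to Z. Closure goes with [D], loss with [D] squared, so at any moment the share of D closing is em/(em + [D]), and that share climbs as [D] falls. Summed from the charge c, with r = em/c, this gives G as a fraction g = r·ln(1 + 1/r). Next comes D + Z → Q, a second bimolecular loss of D. I fold it into em, so em is an effective number read from runs.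

The last readings of alpha average 19.4 %, and those of eta 9.37 %. Solving the rule for em gives a reading of 0.00215 M at 80 °C and 3.29 × 10⁻⁴ M at 45 °C. So closure's activation energy reads about 50.1 kJ mol⁻¹ above that of the folded loss, a figure from these two runs with their scatter. Carried to dawn's 110 °C, em reads 0.00817 M, and my rule gives 50.6 %. Dawn is hotter than the other flasks, so I expect it to lead.

Last comes D + G → E. Alpha's G reads 19.2 % at 1.04 d, where D reads 0.4 %, and 19.8 % at 12.0 d, so within the scatter it holds steady from there on, though that says nothing of E while D lasts. I leave E out.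

The forecast names dawn, with G at 31 % in dusk, 5.6 % in summer, 18 % in midnight and 45 % in dawn. For dawn it stands lower than my figure, and it writes “so I shade the hot flasks down”.

Dawn gives 52.7 % and leads, with dusk at 34.4 %, midnight at 18.5 % and summer at 6.56 %.

    D + Z → Q (k = 0.00700 M⁻¹ s⁻¹, Ea = 79.0 kJ mol⁻¹)
    2 D → Z (k = 0.00580 M⁻¹ s⁻¹, Ea = 83.0 kJ mol⁻¹)
    D → G (k = 5.90 × 10⁻⁵ s⁻¹, Ea = 128 kJ mol⁻¹)
    D + G → E (k = 4.50 × 10⁻⁵ M⁻¹ s⁻¹, Ea = 105 kJ mol⁻¹)
    (constants at 90 °C)

With the step to E struck out, dawn's G comes to 52.9 %. My figure from em4 stands 2.1 percentage points below dawn's result. Dawn's charge starts at 2.45 times em4, so by my rule the stretch to watch is [D] falling below em4, where closure's share passes half. The neighbour flask is dawn with 0.034 M of D at the same temperature, so I keep em4, which gives r = 0.240 and hence G at 39.4 %; that flask computes to G at 40.0 %.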